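**Retrosynthetic overview**
1. Target 22 ⇐ hepta-O-benzyl ether 21 by global hydrogenolysis (last step).
2. 21 ⇐ silyl ether/Weinreb amide 11 + aryne precursor 16: a fluoride-triggered anionic aryne annulation brings in ring A and closes ring C of the flavanone through the aryl ether bond O1–C8a together with the acyl bond C4–C4a.
3. Enabling feature: O1 on C2 and the C4 carbonyl are 1,3-related (O1–C2–C3–C4, a beta-oxy carbonyl), so they span the two adjacent ring-A carbons C8a and C4a; the C5 oxygen of ring A, next to C4a, polarizes the C4a/C8a aryne so that O1 goes to C8a and the carbanion to C4a.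
4. 11 ⇐ beta-keto ester 8 (Noyori hydrogenation sets C2) ⇐ aldehyde 7 (Roskamp homologation) ⇐ Suzuki–Miyaura union C5'–C8'' of 8-iodoflavone 3 and boronate 6.
5. Ring order: flavone rings D, E and F come intact from apigenin 1, ring B from aldehyde 4, ring A from phenol 12 via 16; ring C is the only ring formed, in step 12.

Key step: step 12

Remark: locants without primes refer to the flavanone (rings A and C), single primes to ring B, double primes to the flavone. Ar = 3,4-bis(benzyloxy)-5-{5,7-bis(benzyloxy)-2-[4-(benzyloxy)phenyl]-4-oxo-4H-chromen-8-yl}phenyl. The C5'–C8'' axis is assumed to rotate freely, since the target carries no axial descriptor. Compounds 1, 4 and 12 are taken as purchasable.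

**Step 1**
Reactants: 1 apigenin (5,7-dihydroxy-2-(4-hydroxyphenyl)-4H-chromen-4-one)
Product: 2 5,7-bis(benzyloxy)-2-[4-(benzyloxy)phenyl]-4H-chromen-4-one
Conditions: BnBr (4.5 equiv), Cs2CO3 (5 equiv), Bu4NI (cat.), DMF, 70 °C
Reagents that add atoms: benzyl bromide, BrCc1ccccc1
Why: Williamson ether synthesis in which carbonate-generated phenoxides are benzylated at all three oxygens, the heat and the cesium counter-ion being needed for the hydrogen-bonded 5-OH.

**Step 2**
Reactants: 2 5,7-bis(benzyloxy)-2-[4-(benzyloxy)phenyl]-4H-chromen-4-one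
Product: 3 5,7-bis(benzyloxy)-2-[4-(benzyloxy)phenyl]-8-iodo-4H-chromen-4-one
Conditions: I2 (1.1 equiv), CF3CO2Ag (1.1 equiv), CH2Cl2, 0 °C to rt, dark
Reagents that add atoms: iodine, II
Why: Electrophilic aromatic iodination with silver-activated iodine should occur at C8'', the benzo-ring position ortho and para to the two benzyloxy groups that is favored over C6'' once the 5''-oxygen is etherified, while the deactivated 4-benzyloxyphenyl ring stays untouched.

**Step 3**
Reactants: 4 3-bromo-4,5-dihydroxybenzaldehyde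
Product: 5 3,4-bis(benzyloxy)-5-bromobenzaldehyde
Conditions: BnBr (2.5 equiv), K2CO3 (3 equiv), DMF, 50 °C
Reagents that add atoms: benzyl bromide, BrCc1ccccc1
Why: Williamson ether synthesis of the catechol, which should proceed readily because neither hydroxyl is chelated.

**Step 4**
Reactants: 5 3,4-bis(benzyloxy)-5-bromobenzaldehyde
Product: 6 3,4-bis(benzyloxy)-5-(4,4,5,5-tetramethyl-1,3,2-dioxaborolan-2-yl)benzaldehyde
Conditions: B2pin2 (1.3 equiv), Pd(dppf)Cl2 (5 mol%), KOAc (3 equiv), 1,4-dioxane, 90 °C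
Reagents that add atoms: bis(pinacolato)diboron, CC1(C)OB(OC1(C)C)B1OC(C)(C)C(C)(C)O1
Why: Miyaura borylation of the aryl bromide, which tolerates the aldehyde under the weak acetate base.

**Step 5**
Reactants: 3 5,7-bis(benzyloxy)-2-[4-(benzyloxy)phenyl]-8-iodo-4H-chromen-4-one, 6 3,4-bis(benzyloxy)-5-(4,4,5,5-tetramethyl-1,3,2-dioxaborolan-2-yl)benzaldehyde
Product: 7 3,4-bis(benzyloxy)-5-{5,7-bis(benzyloxy)-2-[4-(benzyloxy)phenyl]-4-oxo-4H-chromen-8-yl}benzaldehyde (Ar–CHO)
Conditions: Pd(OAc)2 (5 mol%), SPhos (10 mol%), K3PO4 (3 equiv), toluene–H2O (10:1), 90 °C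
Reagents that add atoms: none
Why: Suzuki–Miyaura coupling in which the bulky electron-rich SPhos ligand allows oxidative addition to the hindered 8-iodide and reductive elimination to the tri-ortho-substituted C5'–C8'' biaryl.

**Step 6**
Reactants: 7 Ar–CHO
Product: 8 ethyl 3-Ar-3-oxopropanoate
Conditions: ethyl diazoacetate (1.5 equiv), NbCl5 (10 mol%), CH2Cl2, rt
Reagents that add atoms: ethyl diazoacetate, CCOC(=O)C=[N+]=[N-]
Why: Roskamp homologation in which the diazo carbon adds to the NbCl5-activated aldehyde and the diazonium alkoxide loses N2 with a 1,2-hydride shift to give the beta-keto ester.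

**Step 7**
Reactants: 8 ethyl 3-Ar-3-oxopropanoate
Product: 9 ethyl (3S)-3-Ar-3-hydroxypropanoate
Conditions: RuCl2[(R)-BINAP](DMF)n (2 mol%), H2 (50 atm), EtOH–CH2Cl2 (3:1), 50 °C
Reagents that add atoms: none
Why: Noyori asymmetric hydrogenation in which the chelated beta-keto ester receives hydride on the ketone face dictated by (R)-BINAP, giving the S carbinol (the same facial sense that leads to (R)-3-hydroxybutanoates, the descriptor changing because aryl outranks CH2CO2Et) and so setting the future C2, while benzyl ethers and the flavone are not reduced by this catalyst.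

**Step 8**
Reactants: 9 ethyl (3S)-3-Ar-3-hydroxypropanoate
Product: 10 (3S)-3-Ar-3-hydroxy-N-methoxy-N-methylpropanamide
Conditions: MeNHOMe·HCl (4 equiv), AlMe3 (4 equiv), CH2Cl2, 0 °C to rt; cold dilute HCl
Reagents that add atoms: N,O-dimethylhydroxylamine hydrochloride, CNOC.Cl
Why: Weinreb amidation through the dimethylaluminum amide, which converts the ester without touching the carbinol center and installs the acyl group that later holds its tetrahedral adduct.

**Step 9**
Reactants: 10 (3S)-3-Ar-3-hydroxy-N-methoxy-N-methylpropanamide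
Product: 11 (3S)-3-Ar-N-methoxy-N-methyl-3-(trimethylsilyloxy)propanamide
Conditions: TMSCl (1.5 equiv), imidazole (2.5 equiv), CH2Cl2, 0 °C; filtration through Et3N-deactivated silica
Reagents that add atoms: chlorotrimethylsilane, C[Si](C)(C)Cl
Why: Silylation of the secondary alcohol, which removes the only O–H proton from the annulation substrate and stores the alkoxide in fluoride-releasable form.

**Step 10**
Reactants: 12 3,5-bis(benzyloxy)phenol
Product: 13 3,5-bis(benzyloxy)-2-bromophenol
Conditions: NBS (1.0 equiv), CH2Cl2, −78 to −40 °C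
Reagents that add atoms: N-bromosuccinimide, O=C1CCC(=O)N1Br
Why: Electrophilic bromination of the phenol at low temperature should go ortho to the free hydroxyl (C2), since C4 is shielded between the two benzyloxy groups.

**Step 11**
Reactants: 13 3,5-bis(benzyloxy)-2-bromophenol
Product: 16 3,5-bis(benzyloxy)-2-(trimethylsilyl)phenyl trifluoromethanesulfonate, via aryl trimethylsilyl ether 14 (not isolated), via lithium 2-silylphenoxide 15 (not isolated)
Conditions: HMDS (neat), 80 °C, then evaporation; n-BuLi (1.1 equiv), THF, −100 °C; Tf2O (1.2 equiv), −100 to −78 °C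
Reagents that add atoms: hexamethyldisilazane, C[Si](C)(C)N[Si](C)(C)C; trifluoromethanesulfonic anhydride, O=S(=O)(OS(=O)(=O)C(F)(F)F)C(F)(F)F
Why: O-silylation followed by bromine–lithium exchange triggers a retro-Brook 1,3-shift of silicon from oxygen to carbon, and the lithium phenoxide is trapped as the triflate to give the 2-silylaryl triflate aryne precursor, the exchange at −100 °C outrunning deprotonation of the benzyl ethers.

**Step 12**
Reactants: 11 (3S)-3-Ar-N-methoxy-N-methyl-3-(trimethylsilyloxy)propanamide, 16 3,5-bis(benzyloxy)-2-(trimethylsilyl)phenyl trifluoromethanesulfonate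
Product: 21 (2S)-5,7-bis(benzyloxy)-2-Ar-2,3-dihydro-4H-chromen-4-one, via cesium alkoxide 17 (not isolated), via aryne 18 (not isolated), via aryl cesium 19 (not isolated), via hemiaminal alkoxide 20 (not isolated)
Conditions: CsF (4 equiv), 18-crown-6 (2 equiv), THF, 0 °C, 16 (1.5 equiv) added slowly, then rt; AcOH (3 equiv), 0 °C, then water
Reagents that add atoms: none
Why: Proposed new method: fluoride removes both trimethylsilyl groups, turning 11 into cesium alkoxide 17 and 16 into aryne 18 by loss of triflate, and in the proton-free medium the alkoxide oxygen adds to the aryne carbon remote from the flanking benzyloxy group (the future C8a), which forms the O1–C8a aryl ether bond and leaves aryl cesium 19 with its carbanion at C4a, ortho to that benzyloxy group. The carbanion then adds to the Weinreb carbonyl and gives hemiaminal alkoxide 20, which holds C4 as a tetrahedral adduct, so that no enolizable flavanone, and hence no base-induced opening of ring C to a chalcone, is exposed to base until the acetic acid quench releases ketone 21. The closest known reaction types are the fluoride-triggered annulation of arynes with salicylate esters to xanthones and the insertion of arynes into the N–C(O) bond of beta-lactams to 2,3-dihydroquinolin-4-ones; new are a secondary aliphatic alkoxide unmasked from its silyl ether as the nucleophile and a Weinreb amide as the acyl acceptor. Ring C is closed by a formal [4+2] anionic annulation, namely intermolecular O-arylation (O1–C8a) followed by 6-exo-trig acyl capture (C4–C4a). No stereocenter is formed, because no bond to C2 is made or broken, so the S configuration from step 7 is carried through, and the amide-type alkoxide is poorly disposed to retro-aldol cleavage. The selectivities needed are the regiochemistry of aryne addition, secured by the C5 benzyloxy group through aryne distortion and inductive stabilization of the ortho carbanion, and cyclization over protonation of 19, secured by the silyl ether (no O–H) and the aprotic solvent.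

**Step 13**
Reactants: 21 (2S)-5,7-bis(benzyloxy)-2-Ar-2,3-dihydro-4H-chromen-4-one
Product: 22 (2S)-2-{3,4-dihydroxy-5-[5,7-dihydroxy-2-(4-hydroxyphenyl)-4-oxo-4H-chromen-8-yl]phenyl}-5,7-dihydroxy-2,3-dihydro-4H-chromen-4-one (CNP0204144.1)
Conditions: H2 (1 atm), Pd/C (10 wt% Pd), THF–MeOH (1:1), rt
Reagents that add atoms: none
Why: Catalytic hydrogenolysis of the seven aryl benzyl ethers under neutral conditions should leave the flavone C2''=C3'' bond, both carbonyl groups and the benzylic C2–O1 bond intact and should not epimerize C2, whose ring opening needs base.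

**Compound list**
1 | apigenin | O=c1cc(-c2ccc(O)cc2)oc2cc(O)cc(O)c12 | starting material
2 | 5,7-bis(benzyloxy)-2-[4-(benzyloxy)phenyl]-4H-chromen-4-one | O=c1cc(-c2ccc(OCc3ccccc3)cc2)oc2cc(OCc3ccccc3)cc(OCc3ccccc3)c12 | intermediate
3 | 5,7-bis(benzyloxy)-2-[4-(benzyloxy)phenyl]-8-iodo-4H-chromen-4-one | O=c1cc(-c2ccc(OCc3ccccc3)cc2)oc2c(I)c(OCc3ccccc3)cc(OCc3ccccc3)c12 | intermediate
4 | 3-bromo-4,5-dihydroxybenzaldehyde | O=Cc1cc(O)c(O)c(Br)c1 | starting material
5 | 3,4-bis(benzyloxy)-5-bromobenzaldehyde | O=Cc1cc(OCc2ccccc2)c(OCc2ccccc2)c(Br)c1 | intermediate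
6 | 3,4-bis(benzyloxy)-5-(4,4,5,5-tetramethyl-1,3,2-dioxaborolan-2-yl)benzaldehyde | O=Cc1cc(OCc2ccccc2)c(OCc2ccccc2)c(B2OC(C)(C)C(C)(C)O2)c1 | intermediate
7 | Ar–CHO, 3,4-bis(benzyloxy)-5-{5,7-bis(benzyloxy)-2-[4-(benzyloxy)phenyl]-4-oxo-4H-chromen-8-yl}benzaldehyde | O=Cc1cc(OCc2ccccc2)c(OCc2ccccc2)c(-c2c(OCc3ccccc3)cc(OCc3ccccc3)c3c(=O)cc(-c4ccc(OCc5ccccc5)cc4)oc23)c1 | intermediate
8 | ethyl 3-Ar-3-oxopropanoate | CCOC(=O)CC(=O)c1cc(OCc2ccccc2)c(OCc2ccccc2)c(-c2c(OCc3ccccc3)cc(OCc3ccccc3)c3c(=O)cc(-c4ccc(OCc5ccccc5)cc4)oc23)c1 | intermediate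
9 | ethyl (3S)-3-Ar-3-hydroxypropanoate | CCOC(=O)C[C@@H](c1cc(OCc2ccccc2)c(OCc2ccccc2)c(-c2c(OCc3ccccc3)cc(OCc3ccccc3)c3c(=O)cc(-c4ccc(OCc5ccccc5)cc4)oc23)c1)O | intermediate
10 | (3S)-3-Ar-3-hydroxy-N-methoxy-N-methylpropanamide | CON(C)C(=O)C[C@@H](c1cc(OCc2ccccc2)c(OCc2ccccc2)c(-c2c(OCc3ccccc3)cc(OCc3ccccc3)c3c(=O)cc(-c4ccc(OCc5ccccc5)cc4)oc23)c1)O | intermediate
11 | (3S)-3-Ar-N-methoxy-N-methyl-3-(trimethylsilyloxy)propanamide | CON(C)C(=O)C[C@@H](c1cc(OCc2ccccc2)c(OCc2ccccc2)c(-c2c(OCc3ccccc3)cc(OCc3ccccc3)c3c(=O)cc(-c4ccc(OCc5ccccc5)cc4)oc23)c1)O[Si](C)(C)C | intermediate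
12 | 3,5-bis(benzyloxy)phenol | Oc1cc(OCc2ccccc2)cc(OCc2ccccc2)c1 | starting material
13 | 3,5-bis(benzyloxy)-2-bromophenol | Oc1cc(OCc2ccccc2)cc(OCc2ccccc2)c1Br | intermediate
14 | [3,5-bis(benzyloxy)-2-bromophenoxy]trimethylsilane (not isolated) | C[Si](C)(C)Oc1cc(OCc2ccccc2)cc(OCc2ccccc2)c1Br | intermediate
15 | lithium 3,5-bis(benzyloxy)-2-(trimethylsilyl)phenoxide (not isolated) | [Li+].[O-]c1cc(OCc2ccccc2)cc(OCc2ccccc2)c1[Si](C)(C)C | intermediate
16 | 3,5-bis(benzyloxy)-2-(trimethylsilyl)phenyl trifluoromethanesulfonate | C[Si](C)(C)c1c(OS(=O)(=O)C(F)(F)F)cc(OCc2ccccc2)cc1OCc1ccccc1 | intermediate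
17 | cesium alkoxide of 10 (not isolated) | [Cs+].CON(C)C(=O)C[C@@H](c1cc(OCc2ccccc2)c(OCc2ccccc2)c(-c2c(OCc3ccccc3)cc(OCc3ccccc3)c3c(=O)cc(-c4ccc(OCc5ccccc5)cc4)oc23)c1)[O-] | intermediate
18 | 3,5-bis(benzyloxy)benzyne (not isolated) | C1#CC(OCc2ccccc2)=CC(OCc2ccccc2)=C1 | intermediate
19 | aryl cesium: 3,5-bis(benzyloxy)phenyl ether of 10 with the carbanion on the ring carbon between the ether carbon and a benzyloxy carbon, the future C4a (not isolated) | [Cs+].CON(C)C(=O)C[C@@H](c1cc(OCc2ccccc2)c(OCc2ccccc2)c(-c2c(OCc3ccccc3)cc(OCc3ccccc3)c3c(=O)cc(-c4ccc(OCc5ccccc5)cc4)oc23)c1)Oc1cc(OCc2ccccc2)cc(OCc2ccccc2)[c-]1 | intermediate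
20 | cesium (2S)-5,7-bis(benzyloxy)-2-Ar-4-[methoxy(methyl)amino]chroman-4-olate, C4 epimers (not isolated) | [Cs+].CON(C)C1([O-])C[C@@H](c2cc(OCc3ccccc3)c(OCc3ccccc3)c(-c3c(OCc4ccccc4)cc(OCc4ccccc4)c4c(=O)cc(-c5ccc(OCc6ccccc6)cc5)oc34)c2)Oc2cc(OCc3ccccc3)cc(OCc3ccccc3)c21 | intermediate
21 | (2S)-5,7-bis(benzyloxy)-2-Ar-2,3-dihydro-4H-chromen-4-one (hepta-O-benzyl ether of the target) | O=C1C[C@@H](c2cc(OCc3ccccc3)c(OCc3ccccc3)c(-c3c(OCc4ccccc4)cc(OCc4ccccc4)c4c(=O)cc(-c5ccc(OCc6ccccc6)cc5)oc34)c2)Oc2cc(OCc3ccccc3)cc(OCc3ccccc3)c21 | intermediate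
22 | (2S)-2-{3,4-dihydroxy-5-[5,7-dihydroxy-2-(4-hydroxyphenyl)-4-oxo-4H-chromen-8-yl]phenyl}-5,7-dihydroxy-2,3-dihydro-4H-chromen-4-one | O=C1C[C@@H](c2cc(O)c(O)c(-c3c(O)cc(O)c4c(=O)cc(-c5ccc(O)cc5)oc34)c2)Oc2cc(O)cc(O)c21 | target

**Step count and risks**
Total step count: 13. Longest linear sequence: 9 steps (1, 2, 5, 6, 7, 8, 9, 12, 13).

Steps most likely to fail:

1. Step 12 (proposed new method). What may go wrong: protonation of, or intramolecular proton transfer to, aryl cesium 19 before acyl capture; hydride transfer from the alkoxide to the aryne; or premature collapse of 20 in the flask, which would expose the flavanone to base and erode C2 by ring opening and reclosure. Fallback with known chemistry, setting out from 10 and returning at 21: 5-fluororesorcinol F1 (purchased) would be benzylated (BnBr, K2CO3, DMF) to 1,3-bis(benzyloxy)-5-fluorobenzene F2. Bromination with NBS in MeCN, at the position between fluorine and one benzyloxy group and para to the other, would give 1,5-bis(benzyloxy)-2-bromo-3-fluorobenzene F3. Bromine–lithium exchange (n-BuLi, THF, −78 °C) would give [2,4-bis(benzyloxy)-6-fluorophenyl]lithium F4 (not isolated). Three equivalents of F4 would be added to unprotected 10, the first deprotonating the hydroxyl, to give after work-up the beta-hydroxy ketone (3S)-1-[2,4-bis(benzyloxy)-6-fluorophenyl]-3-Ar-3-hydroxypropan-1-one F5. Intramolecular SNAr of its alkoxide on the ortho-fluorine (Cs2CO3, DMF, 40 °C) would then form the same O1–C8a bond and give 21.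

2. Step 6. What may go wrong: aryl migration instead of hydride migration in the diazonium alkoxide of this electron-rich aldehyde, and sequestration of the Lewis acid by the flavone carbonyl. Fallback, setting out from 7 and returning at 8: aldol addition of the lithium enolate of ethyl acetate (LDA, EtOAc, THF, −78 °C) would give racemic ethyl 3-Ar-3-hydroxypropanoate F6, and Dess–Martin oxidation (CH2Cl2, rt) would give 8.

3. Step 13. What may go wrong: over-reduction (saturation of the flavone C2''=C3'' bond or hydrogenolysis of the benzylic C2–O1 bond) and stalling at partly benzylated stages through poor solubility. Fallback, setting out from 21 and arriving directly at 22: non-reductive cleavage of all seven benzyl ethers with BCl3 and pentamethylbenzene as cation scavenger in CH2Cl2 at −78 °C, followed by a methanol quench; this fallback makes no new compound (F0).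

**Further compounds**
F1 | step 12 | 5-fluororesorcinol (purchased) | Oc1cc(O)cc(F)c1
F2 | step 12 | 1,3-bis(benzyloxy)-5-fluorobenzene | Fc1cc(OCc2ccccc2)cc(OCc2ccccc2)c1
F3 | step 12 | 1,5-bis(benzyloxy)-2-bromo-3-fluorobenzene | Fc1cc(OCc2ccccc2)cc(OCc2ccccc2)c1Br
F4 | step 12 | [2,4-bis(benzyloxy)-6-fluorophenyl]lithium | [Li]c1c(F)cc(OCc2ccccc2)cc1OCc1ccccc1
F5 | step 12 | (3S)-1-[2,4-bis(benzyloxy)-6-fluorophenyl]-3-Ar-3-hydroxypropan-1-one | O=C(C[C@@H](c1cc(OCc2ccccc2)c(OCc2ccccc2)c(-c2c(OCc3ccccc3)cc(OCc3ccccc3)c3c(=O)cc(-c4ccc(OCc5ccccc5)cc4)oc23)c1)O)c1c(F)cc(OCc2ccccc2)cc1OCc1ccccc1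
F6 | step 6 | racemic ethyl 3-Ar-3-hydroxypropanoate | CCOC(=O)CC(O)c1cc(OCc2ccccc2)c(OCc2ccccc2)c(-c2c(OCc3ccccc3)cc(OCc3ccccc3)c3c(=O)cc(-c4ccc(OCc5ccccc5)cc4)oc23)c1
F0 | step 13 | none | none
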